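**Strategy.** The chroman ring is cut at C4–C4a and O1–C8a. This turns ring A into 3,5-bis(benzyloxy)benzyne and the rest into an open C2–C3–C4 chain that already carries both stereocentres, set by one Evans glycolate aldol. In the key step the C2 alkoxide adds to the aryne and the resulting aryl anion closes onto the C4 chloride, so the pyran ring forms in one operation. The step exploits the oxygenation pattern of ring A: O1 sits at C8a, meta to the oxygens on C5 and C7, and C4a is flanked by the C5 oxygen, which is exactly the polarity of a 3-alkoxyaryne. Deallylation, galloylation and hydrogenolysis finish the synthesis.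

Key step: step 7

Remark: flavan numbering (O1, C2, C3, C4, C4a, C5 to C8, C8a) is used for the corresponding atoms of all chain and chroman compounds; compounds 1, 6, 7, 10 and 23 are taken as purchasable.

Step 1
Reactants: 1 3,5-bis(benzyloxy)phenol
Product: 2 2-bromo-3,5-bis(benzyloxy)phenol
Conditions: NBS (1.0 equiv), i-Pr2NH (cat.), CH2Cl2, −78 → 0 °C
Reagents that add atoms: N-bromosuccinimide, O=C1CCC(=O)N1Br
Why: Electrophilic aromatic bromination under the amine-catalysed NBS protocol should deliver bromine ortho to the free hydroxyl, so that the position between OH and OBn is favoured over the one between the two OBn groups.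

Step 2
Reactants: 2 2-bromo-3,5-bis(benzyloxy)phenol
Product: 5 3,5-bis(benzyloxy)-2-(trimethylsilyl)phenyl trifluoromethanesulfonate, via aryl trimethylsilyl ether 3 (not isolated), via lithium 2-silylphenoxide 4 (not isolated)
Conditions: HMDS, THF, 65 °C, then evaporation; n-BuLi, THF, −100 → −78 °C; Tf2O, −100 → −78 °C
Reagents that add atoms: hexamethyldisilazane, C[Si](C)(C)N[Si](C)(C)C; trifluoromethanesulfonic anhydride, O=S(=O)(OS(=O)(=O)C(F)(F)F)C(F)(F)F
Why: O-silylation, bromine–lithium exchange and a 1,3 O→C silyl shift (retro-Brook rearrangement) place TMS on the formerly brominated carbon, and the freed phenoxide is triflated, which is the standard route to ortho-silylaryl triflate aryne precursors.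

Step 3
Reactants: 6 2-(allyloxy)acetic acid; 7 (S)-4-benzyloxazolidin-2-one
Product: 9 (S)-3-[2-(allyloxy)acetyl]-4-benzyloxazolidin-2-one, via mixed pivalic anhydride 8 (not isolated)
Conditions: PivCl, Et3N, THF, −20 °C; then 7, LiCl, −20 °C → rt
Reagents that add atoms: none
Why: N-acylation of the oxazolidinone by the mixed anhydride under LiCl/Et3N activation should occur at the unhindered glycolyl carbonyl and not at the pivaloyl carbonyl.

Step 4
Reactants: 9 (S)-3-[2-(allyloxy)acetyl]-4-benzyloxazolidin-2-one; 10 4-(benzyloxy)benzaldehyde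
Product: 13 (S)-3-[(2S,3R)-2-(allyloxy)-3-[4-(benzyloxy)phenyl]-3-hydroxypropanoyl]-4-benzyloxazolidin-2-one, via (Z)-boron enolate 11 (not isolated), via boron aldolate 12 (not isolated)
Conditions: Bu2BOTf, Et3N, CH2Cl2, −78 → 0 °C; then 10, −78 → 0 °C; H2O2, MeOH, pH 7 buffer, 0 °C
Reagents that add atoms: none
Why: Evans syn aldol reaction, in which the (Z)-boron enolate reacts through a Zimmerman–Traxler chair on the face away from the benzyl group of the dipole-minimised auxiliary and so sets both stereocentres (the later C3 and C2) in the syn relationship with 2S,3R configuration.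

Step 5
Reactants: 13 the aldol adduct
Product: 14 (1R,2R)-2-(allyloxy)-1-[4-(benzyloxy)phenyl]propane-1,3-diol
Conditions: NaBH4, THF/H2O (4:1), 0 °C → rt
Reagents that add atoms: none
Why: Reductive cleavage of the N-acyloxazolidinone by borohydride should give the primary alcohol and return the auxiliary without touching either stereocentre.

Step 6
Reactants: 14 (1R,2R)-2-(allyloxy)-1-[4-(benzyloxy)phenyl]propane-1,3-diol
Product: 16 (1R,2S)-2-(allyloxy)-1-[4-(benzyloxy)phenyl]-3-chloropropan-1-ol, via primary mesylate 15 (not isolated)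
Conditions: MsCl (1.05 equiv), 2,4,6-collidine, CH2Cl2, −10 °C; then LiCl, DMF, 60 °C
Reagents that add atoms: lithium chloride, [Li+].[Cl-]
Why: Chemoselective sulfonylation of the primary hydroxyl (collidine conditions discriminate against the hindered secondary benzylic hydroxyl) followed by SN2 displacement with chloride should give the chloride without involving the stereocentres.

Step 7
Reactants: 16 (1R,2S)-2-(allyloxy)-1-[4-(benzyloxy)phenyl]-3-chloropropan-1-ol; 5 3,5-bis(benzyloxy)-2-(trimethylsilyl)phenyl trifluoromethanesulfonate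
Product: 20 (2R,3R)-3-(allyloxy)-5,7-bis(benzyloxy)-2-[4-(benzyloxy)phenyl]chromane, via potassium alkoxide 17 (not isolated), via 3,5-bis(benzyloxy)benzyne 18 (not isolated), via aryl anion 19 (not isolated)
Conditions: KH (1.0 equiv), THF, 0 °C; then 5 (1.5 equiv), CsF, 18-crown-6, THF, −20 °C → rt
Reagents that add atoms: none
Why: Proposed new method: fluoride removes the TMS group of 5 with loss of triflate to give 3,5-bis(benzyloxy)benzyne 18, the preformed alkoxide 17 adds to it, and the aryl anion 19 displaces chloride from C4, so that O1–C8a and C4–C4a should form in one flask. The closest known reaction types are aryne annulations with partners that carry a nucleophile and an electrophile (phenoxide addition, then closure of the aryl anion onto an ester or an enone) and the Parham cyclialkylation of 2-(3-halopropoxy)aryllithiums to chromans; an aliphatic 3-chloroalkoxide has not been shown as the four-atom partner. The pyran ring closes in the 6-exo-tet mode. No stereocentre is formed: C2 keeps its C–O bond (the carbinol oxygen becomes O1) and C3 is a spectator, so both are carried over from 16. The step needs addition of oxygen at C8a and not at C4a, which the benzyloxy group beside the aryne bond secures because attack at the remote carbon places the carbanion next to this inductively withdrawing oxygen; it also needs ring closure to outrun protonation and oxetane formation, which the absence of an O–H donor (alkoxide made with KH), the poor chloride leaving group and the slow 4-exo-tet closure should secure.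

Step 8
Reactants: 20 (2R,3R)-3-(allyloxy)-5,7-bis(benzyloxy)-2-[4-(benzyloxy)phenyl]chromane
Product: 22 (2R,3R)-5,7-bis(benzyloxy)-2-[4-(benzyloxy)phenyl]chroman-3-ol, via (E)-prop-1-enyl ether 21 (not isolated)
Conditions: [Ir(cod)(PMePh2)2]PF6 (cat., activated with H2, then degassed), THF, rt; then 0.5 M aq. HCl, THF, rt
Reagents that add atoms: none
Why: Iridium hydride-catalysed isomerisation of the allyl ether to the prop-1-enyl ether and mild acid hydrolysis of this enol ether should free the 3-hydroxyl while benzyl ethers and the flavan ring stay intact.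

Step 9
Reactants: 22 (2R,3R)-5,7-bis(benzyloxy)-2-[4-(benzyloxy)phenyl]chroman-3-ol; 23 3,4,5-tris(benzyloxy)benzoic acid
Product: 24 (2R,3R)-5,7-bis(benzyloxy)-2-[4-(benzyloxy)phenyl]chroman-3-yl 3,4,5-tris(benzyloxy)benzoate
Conditions: EDC·HCl, DMAP, CH2Cl2, rt
Reagents that add atoms: none
Why: Steglich esterification, in which DMAP transfers the carbodiimide-activated tribenzylgalloyl group to the secondary 3-hydroxyl without affecting C2 or C3.

Step 10
Reactants: 24 the hexabenzyl ether
Product: 25 (2R,3R)-5,7-dihydroxy-2-(4-hydroxyphenyl)chroman-3-yl 3,4,5-trihydroxybenzoate ((−)-epiafzelechin 3-O-gallate, CID467295)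
Conditions: H2 (1 atm), Pd(OH)2/C, THF/MeOH, rt
Reagents that add atoms: none
Why: Catalytic hydrogenolysis should cleave all six benzyl ethers while the ester and the cyclic benzylic ether O1–C2 survive under these mild conditions.

**Compound list**

1 | 3,5-bis(benzyloxy)phenol | Oc1cc(OCc2ccccc2)cc(OCc2ccccc2)c1 | starting material
2 | 2-bromo-3,5-bis(benzyloxy)phenol | Oc1cc(OCc2ccccc2)cc(OCc2ccccc2)c1Br | intermediate
3 | [2-bromo-3,5-bis(benzyloxy)phenoxy]trimethylsilane | C[Si](C)(C)Oc1cc(OCc2ccccc2)cc(OCc2ccccc2)c1Br | intermediate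
4 | lithium 3,5-bis(benzyloxy)-2-(trimethylsilyl)phenoxide | [Li+].[O-]c1cc(OCc2ccccc2)cc(OCc2ccccc2)c1[Si](C)(C)C | intermediate
5 | 3,5-bis(benzyloxy)-2-(trimethylsilyl)phenyl trifluoromethanesulfonate | C[Si](C)(C)c1c(OS(=O)(=O)C(F)(F)F)cc(OCc2ccccc2)cc1OCc1ccccc1 | intermediate
6 | 2-(allyloxy)acetic acid | C=CCOCC(=O)O | starting material
7 | (S)-4-benzyloxazolidin-2-one | O=C1OC[C@H](Cc2ccccc2)N1 | starting material
8 | 2-(allyloxy)acetic pivalic anhydride | C=CCOCC(=O)OC(=O)C(C)(C)C | intermediate
9 | (S)-3-[2-(allyloxy)acetyl]-4-benzyloxazolidin-2-one | C=CCOCC(=O)N1[C@@H](Cc2ccccc2)COC1=O | intermediate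
10 | 4-(benzyloxy)benzaldehyde | O=Cc1ccc(OCc2ccccc2)cc1 | starting material
11 | (Z)-dibutylboron enolate of 9 | CCCCB(CCCC)O/C(=C\OCC=C)N1[C@@H](Cc2ccccc2)COC1=O | intermediate
12 | dibutylboron aldolate of 13 | C=CCO[C@@H]([C@H](OB(CCCC)CCCC)c1ccc(OCc2ccccc2)cc1)C(=O)N1[C@@H](Cc2ccccc2)COC1=O | intermediate
13 | (S)-3-[(2S,3R)-2-(allyloxy)-3-[4-(benzyloxy)phenyl]-3-hydroxypropanoyl]-4-benzyloxazolidin-2-one | C=CCO[C@@H]([C@H](O)c1ccc(OCc2ccccc2)cc1)C(=O)N1[C@@H](Cc2ccccc2)COC1=O | intermediate
14 | (1R,2R)-2-(allyloxy)-1-[4-(benzyloxy)phenyl]propane-1,3-diol | C=CCO[C@@H]([C@H](O)c1ccc(OCc2ccccc2)cc1)CO | intermediate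
15 | (2R,3R)-2-(allyloxy)-3-[4-(benzyloxy)phenyl]-3-hydroxypropyl methanesulfonate | C=CCO[C@@H]([C@H](O)c1ccc(OCc2ccccc2)cc1)COS(C)(=O)=O | intermediate
16 | (1R,2S)-2-(allyloxy)-1-[4-(benzyloxy)phenyl]-3-chloropropan-1-ol | C=CCO[C@@H]([C@H](O)c1ccc(OCc2ccccc2)cc1)CCl | intermediate
17 | potassium (1R,2S)-2-(allyloxy)-1-[4-(benzyloxy)phenyl]-3-chloropropan-1-olate | C=CCO[C@@H]([C@H]([O-])c1ccc(OCc2ccccc2)cc1)CCl.[K+] | intermediate
18 | 3,5-bis(benzyloxy)benzyne (1,2-didehydro-3,5-bis(benzyloxy)benzene) | C1#CC(OCc2ccccc2)=CC(OCc2ccccc2)=C1 | intermediate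
19 | potassium 2-{[(1R,2S)-2-(allyloxy)-1-[4-(benzyloxy)phenyl]-3-chloropropyl]oxy}-4,6-bis(benzyloxy)benzen-1-ide | C=CCO[C@@H]([C@H](OC1=CC(OCc2ccccc2)=CC(OCc2ccccc2)=[C-]1)c1ccc(OCc2ccccc2)cc1)CCl.[K+] | intermediate
20 | (2R,3R)-3-(allyloxy)-5,7-bis(benzyloxy)-2-[4-(benzyloxy)phenyl]chromane | C=CCO[C@@H]1Cc2c(OCc3ccccc3)cc(OCc3ccccc3)cc2O[C@@H]1c1ccc(OCc2ccccc2)cc1 | intermediate
21 | (2R,3R)-5,7-bis(benzyloxy)-2-[4-(benzyloxy)phenyl]-3-[(E)-prop-1-enyloxy]chromane | C/C=C/O[C@@H]1Cc2c(OCc3ccccc3)cc(OCc3ccccc3)cc2O[C@@H]1c1ccc(OCc2ccccc2)cc1 | intermediate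
22 | (2R,3R)-5,7-bis(benzyloxy)-2-[4-(benzyloxy)phenyl]chroman-3-ol | O[C@@H]1Cc2c(OCc3ccccc3)cc(OCc3ccccc3)cc2O[C@@H]1c1ccc(OCc2ccccc2)cc1 | intermediate
23 | 3,4,5-tris(benzyloxy)benzoic acid | O=C(O)c1cc(OCc2ccccc2)c(OCc2ccccc2)c(OCc2ccccc2)c1 | starting material
24 | (2R,3R)-5,7-bis(benzyloxy)-2-[4-(benzyloxy)phenyl]chroman-3-yl 3,4,5-tris(benzyloxy)benzoate | O=C(O[C@@H]1Cc2c(OCc3ccccc3)cc(OCc3ccccc3)cc2O[C@@H]1c1ccc(OCc2ccccc2)cc1)c1cc(OCc2ccccc2)c(OCc2ccccc2)c(OCc2ccccc2)c1 | intermediate
25 | (2R,3R)-5,7-dihydroxy-2-(4-hydroxyphenyl)chroman-3-yl 3,4,5-trihydroxybenzoate | O=C(O[C@@H]1Cc2c(O)cc(O)cc2O[C@@H]1c1ccc(O)cc1)c1cc(O)c(O)c(O)c1 | target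

**Step count and risks**

Total steps: 10. Longest linear sequence: 8 steps (steps 3 to 10, from 6 and 7 to 25); steps 1 and 2 form the second branch, which joins at step 7.

Steps most likely to fail:

1. Step 7 (proposed new method). The aryl anion may be protonated before it cyclises, the chloroalkoxide may close to an oxetane before it meets the aryne, or the alkoxide may add too slowly to the short-lived aryne. The fallback sets out from 16 and 5 and comes back at 22, so that it also takes the place of step 8. It makes the same two bonds in separate, known operations. Without KH, 16 and 5 with CsF in MeCN at room temperature should give the simple O-arylation product (known arylation of alcohols by arynes, the aryl anion being quenched by the hydroxyl proton), the aryl ether F1, in which both ring positions ortho to the new oxygen are equivalent. Iridium-catalysed isomerisation as in step 8 would give the prop-1-enyl ether F2, and mild aqueous acid the chlorohydrin F3. K2CO3 in MeOH should close the epoxide F4. BF3·OEt2 in CH2Cl2 at −78 °C (or hexafluoroisopropanol alone) should then bring about the known 6-endo Friedel–Crafts epoxide–arene cyclisation of aryl glycidyl-type ethers, the activated ring attacking the CH2 terminus, to give chroman-3-ol 22 with C2 and C3 unchanged.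

2. Step 6. Sulfonylation may not discriminate cleanly between the primary and the benzylic hydroxyl, and the electron-rich benzylic alcohol may ionise or be substituted during the chloride displacement. The fallback sets out from 13 and comes back at 16, replacing chemoselectivity by protection. TESOTf and 2,6-lutidine mask the benzylic hydroxyl to give the silyl ether F5. LiBH4 in Et2O/MeOH removes the auxiliary to give the primary alcohol F6. An Appel reaction (PPh3, CCl4, pyridine) on the only free hydroxyl gives the chloride F7. TBAF buffered with AcOH in THF returns 16.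

3. Step 1. Bromination may occur para to the hydroxyl (between the two benzyloxy groups) or twice. The fallback sets out from 1 and comes back at 5, fixing the position by directed ortho metalation instead of electrophilic substitution. ClCONEt2 and NaH give the O-aryl diethylcarbamate F8. Lithiation with s-BuLi/TMEDA in THF at −78 °C at the position flanked by the carbamate and a benzyloxy group, then a TMSCl quench, gives the silyl carbamate F9. LiAlH4 in THF removes the carbamate to give the silylphenol F10. Tf2O and pyridine give 5.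

**Further compounds**

F1 | step 7 | 1-{[(1R,2S)-2-(allyloxy)-1-[4-(benzyloxy)phenyl]-3-chloropropyl]oxy}-3,5-bis(benzyloxy)benzene | C=CCO[C@@H]([C@H](Oc1cc(OCc2ccccc2)cc(OCc2ccccc2)c1)c1ccc(OCc2ccccc2)cc1)CCl
F2 | step 7 | 1-{[(1R,2S)-1-[4-(benzyloxy)phenyl]-3-chloro-2-[(E)-prop-1-enyloxy]propyl]oxy}-3,5-bis(benzyloxy)benzene | C/C=C/O[C@@H]([C@H](Oc1cc(OCc2ccccc2)cc(OCc2ccccc2)c1)c1ccc(OCc2ccccc2)cc1)CCl
F3 | step 7 | (2S,3R)-3-[3,5-bis(benzyloxy)phenoxy]-3-[4-(benzyloxy)phenyl]-1-chloropropan-2-ol | O[C@@H]([C@H](Oc1cc(OCc2ccccc2)cc(OCc2ccccc2)c1)c1ccc(OCc2ccccc2)cc1)CCl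
F4 | step 7 | 1,3-bis(benzyloxy)-5-{(R)-[4-(benzyloxy)phenyl][(2R)-oxiran-2-yl]methoxy}benzene | O1C[C@@H]1[C@H](Oc1cc(OCc2ccccc2)cc(OCc2ccccc2)c1)c1ccc(OCc2ccccc2)cc1
F5 | step 6 | (S)-3-[(2S,3R)-2-(allyloxy)-3-[4-(benzyloxy)phenyl]-3-[(triethylsilyl)oxy]propanoyl]-4-benzyloxazolidin-2-one | C=CCO[C@@H]([C@H](O[Si](CC)(CC)CC)c1ccc(OCc2ccccc2)cc1)C(=O)N1[C@@H](Cc2ccccc2)COC1=O
F6 | step 6 | (2R,3R)-2-(allyloxy)-3-[4-(benzyloxy)phenyl]-3-[(triethylsilyl)oxy]propan-1-ol | C=CCO[C@@H]([C@H](O[Si](CC)(CC)CC)c1ccc(OCc2ccccc2)cc1)CO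
F7 | step 6 | {[(1R,2S)-2-(allyloxy)-1-[4-(benzyloxy)phenyl]-3-chloropropyl]oxy}triethylsilane | C=CCO[C@@H]([C@H](O[Si](CC)(CC)CC)c1ccc(OCc2ccccc2)cc1)CCl
F8 | step 1 | 3,5-bis(benzyloxy)phenyl diethylcarbamate | CCN(CC)C(=O)Oc1cc(OCc2ccccc2)cc(OCc2ccccc2)c1
F9 | step 1 | 3,5-bis(benzyloxy)-2-(trimethylsilyl)phenyl diethylcarbamate | CCN(CC)C(=O)Oc1cc(OCc2ccccc2)cc(OCc2ccccc2)c1[Si](C)(C)C
F10 | step 1 | 3,5-bis(benzyloxy)-2-(trimethylsilyl)phenol | Oc1cc(OCc2ccccc2)cc(OCc2ccccc2)c1[Si](C)(C)C
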